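**Retrosynthetic overview**
- The strategy rests on ring A (C4a, C5, C6, C7, C8, C8a). It carries OMe on C5, methyl on C6 and OH on C7. C5–C8 with these groups is the carbon chain of a 2-methylacetoacetate-type diene, and the fusion bond C4a–C8a is the C5=C6 bond of a 4-pyranone (ring C).
- Last disconnection: the 4'-O-benzyl ether. Key disconnection: C8–C8a and C4a–C5, which leads back to a 3-aryl-5-bromo-4H-pyran-4-one and 1,1-dimethoxy-2-methyl-3-(trimethylsilyloxy)buta-1,3-diene. The bromine and one methoxy group leave, and their loss provides the unsaturation of the arene.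
- The bromopyranone comes from symmetrical 3,5-dibromo-4H-pyran-4-one by one Suzuki–Miyaura coupling (C3–C1'). The diene comes from trimethyl orthopropionate and acetyl chloride.
- Ring order: rings C and B are bought and joined first. Ring A is the only ring built, and it is built last.

Key step: step 8

Remark: the target has no stereocentre, stereogenic axis or stereogenic double bond. It is achiral, so the route needs no stereocontrol.

**Step 1**
Reactants: 1 4H-pyran-4-one
Product: 3 3,5-dibromo-4H-pyran-4-one, via 3-bromo-4H-pyran-4-one 2 (not isolated)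
Conditions: Br2 (2.3 equiv), pyridine (2.5 equiv), CH2Cl2, 0 °C → reflux
Reagents that add atoms: bromine, BrBr
Why: Electrophilic α-bromination of a vinylogous ester by addition–elimination should occur only at C3 and C5, the nucleophilic enol-ether carbons, with pyridine taking up HBr so that the pyranone is restored after each bromination.

**Step 2**
Reactants: 4 4-bromo-2,6-dimethoxyphenol
Product: 5 2-(benzyloxy)-5-bromo-1,3-dimethoxybenzene
Conditions: BnBr (1.1 equiv), K2CO3 (1.5 equiv), DMF, 50 °C
Reagents that add atoms: benzyl bromide, BrCc1ccccc1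
Why: Williamson ether synthesis on the only acidic OH, under conditions that leave the aryl bromide untouched.

**Step 3**
Reactants: 5 2-(benzyloxy)-5-bromo-1,3-dimethoxybenzene
Product: 6 2-[4-(benzyloxy)-3,5-dimethoxyphenyl]-4,4,5,5-tetramethyl-1,3,2-dioxaborolane
Conditions: B2pin2 (1.1 equiv), Pd(dppf)Cl2 (3 mol %), KOAc (3 equiv), 1,4-dioxane, 90 °C
Reagents that add atoms: bis(pinacolato)diboron, CC1(C)OB(OC1(C)C)B1OC(C)(C)C(C)(C)O1
Why: Miyaura borylation of an aryl bromide, in which the ethers are inert and the weak base KOAc should suppress homocoupling.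

**Step 4**
Reactants: 3 3,5-dibromo-4H-pyran-4-one; 6 2-[4-(benzyloxy)-3,5-dimethoxyphenyl]-4,4,5,5-tetramethyl-1,3,2-dioxaborolane
Product: 7 3-[4-(benzyloxy)-3,5-dimethoxyphenyl]-5-bromo-4H-pyran-4-one
Conditions: 3 (2.5 equiv), 6 (1.0 equiv), Pd(dppf)Cl2 (3 mol %), K3PO4 (2 equiv), 1,4-dioxane/H2O 10:1, 60 °C; excess 3 recovered by chromatography
Reagents that add atoms: none
Why: Suzuki–Miyaura coupling at an α-bromo-enone C(sp2)–Br bond, as practised on 3-halochromones and 3-halopyranones, should stop at the mono stage because the two C–Br bonds of 3 are equivalent, 3 is in excess, and the more electron-poor dibromide should add to Pd(0) faster than 7.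

**Step 5**
Reactants: 8 trimethyl orthopropionate
Product: 9 1,1-dimethoxyprop-1-ene
Conditions: Al(OtBu)3 (1.0 equiv), neat, 180–200 °C, slow fractional distillation under N2
Reagents that add atoms: none
Why: Aluminium-alkoxide-promoted dealcoholation of an orthoester, in which the methanol lost is bound to aluminium and the volatile ketene acetal leaves the basic melt by distillation.

**Step 6**
Reactants: 9 1,1-dimethoxyprop-1-ene; 10 acetyl chloride
Product: 11 4,4-dimethoxy-3-methylbut-3-en-2-one
Conditions: 10 (1.05 equiv), pyridine (1.2 equiv), CH2Cl2, −20 °C → rt; salt filtered off under N2, distillation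
Reagents that add atoms: none
Why: C-acylation of an electron-rich ketene acetal by N-acetylpyridinium chloride, followed by loss of the acidic proton between the carbonyl and the dimethoxycarbenium carbon, is the acylation–deprotonation known for ketene acetals and enol ethers and should give the push–pull enone.

**Step 7**
Reactants: 11 4,4-dimethoxy-3-methylbut-3-en-2-one
Product: 12 1,1-dimethoxy-2-methyl-3-(trimethylsilyloxy)buta-1,3-diene
Conditions: TMSCl (1.5 equiv), Et3N (2 equiv), ZnCl2 (3 mol %), toluene, 40 °C; filtration under N2, distillation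
Reagents that add atoms: chlorotrimethylsilane, C[Si](C)(C)Cl
Why: Enol silylation with TMSCl/Et3N/ZnCl2, the method used for the parent 1,1-dimethoxy-3-silyloxybutadiene, can give only one diene because the acetyl CH3 is the sole enolisable position.

**Step 8**
Reactants: 7 3-[4-(benzyloxy)-3,5-dimethoxyphenyl]-5-bromo-4H-pyran-4-one; 12 1,1-dimethoxy-2-methyl-3-(trimethylsilyloxy)buta-1,3-diene
Product: 16 3-[4-(benzyloxy)-3,5-dimethoxyphenyl]-7-hydroxy-5-methoxy-6-methyl-4H-chromen-4-one, via silyloxypyrylium triflate 13 (not isolated), via C6 Michael adduct 14 (not isolated), via ring-fusion bromide 15 (not isolated)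
Conditions: TMSOTf (1.1 equiv), 2,6-lutidine (0.2 equiv), CH2Cl2, 0 °C → rt; 12 (1.5 equiv), −78 °C → rt; DBU (3.5 equiv), rt → 40 °C; 1 M HCl work-up
Reagents that add atoms: trimethylsilyl trifluoromethanesulfonate, C[Si](C)(C)OS(=O)(=O)C(F)(F)F (its atoms sit only in 13 and 14; none stays in 16)
Why: Proposed new method: O-silylation turns 7 into the 4-silyloxypyrylium ion 13, whose C6 takes up the nucleophilic CH2 terminus of 12 in a vinylogous Mukaiyama–Michael addition (C8–C8a) to give the 2H-pyran 14, and the bromo silyl enol ether carbon of 14 (pyranone C5, later C4a) then adds to the silyl-triflate-activated β,β-dimethoxyenone carbon with loss of MeOSiMe3 (C4a–C5) to give 15. The closest known reaction types are the silyl-triflate-promoted Michael–Michael fusion of a cyclohexanone ring onto C2–C3 of chromones with 2-silyloxybutadienes and the annulation of 2-haloquinones with 1,1-dialkoxy-3-silyloxybutadienes, neither of which has been run on a monocyclic 3-halo-4-pyranone. Ring A closes by a 6-endo-trig addition–elimination (formally a stepwise [4+2]), and no stereocentre remains because the transient centres C4a and C8a of 15 are erased on aromatisation. DBU enolises the C7 ketone towards C8 and removes HBr from C8a–H and C4a–Br; if H and Br stand cis at the ring fusion, C8a can invert by reversible β-elimination and re-addition of O1 from the C7 enolate, and formation of the arene drives the loss. The step needs attack at C6 and not at C2, which should be secured because C6 lies next to the small, inductively withdrawing bromine while C2 is flanked by the twisted trialkoxyphenyl group, and only the C6 adduct carries a leaving group on the carbon that must close, so a C2 adduct cannot reach an arene. The head-to-tail sense (CH2 to the β-carbon, acetal carbon to the α-carbon of the enone) follows from the polarity of both partners and places OMe on C5, methyl on C6 and OH on C7.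

**Step 9**
Reactants: 16 3-[4-(benzyloxy)-3,5-dimethoxyphenyl]-7-hydroxy-5-methoxy-6-methyl-4H-chromen-4-one
Product: 17 7-hydroxy-3-(4-hydroxy-3,5-dimethoxyphenyl)-5-methoxy-6-methyl-4H-chromen-4-one (CNP0425497.0)
Conditions: H2 (1 atm), 10 % Pd/C, EtOAc/MeOH, rt, stopped after one equivalent of H2
Reagents that add atoms: none
Why: Catalytic hydrogenolysis of a benzyl aryl ether, which should spare the methyl ethers and, with the uptake limited, the more slowly reduced C2=C3 bond of the isoflavone.

**Compound list**
1 | 4H-pyran-4-one | O=c1ccocc1 | starting material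
2 | 3-bromo-4H-pyran-4-one (not isolated in step 1) | O=c1ccocc1Br | intermediate
3 | 3,5-dibromo-4H-pyran-4-one | O=c1c(Br)cocc1Br | intermediate
4 | 4-bromo-2,6-dimethoxyphenol | COc1cc(Br)cc(OC)c1O | starting material
5 | 2-(benzyloxy)-5-bromo-1,3-dimethoxybenzene | COc1cc(Br)cc(OC)c1OCc1ccccc1 | intermediate
6 | 2-[4-(benzyloxy)-3,5-dimethoxyphenyl]-4,4,5,5-tetramethyl-1,3,2-dioxaborolane | COc1cc(B2OC(C)(C)C(C)(C)O2)cc(OC)c1OCc1ccccc1 | intermediate
7 | 3-[4-(benzyloxy)-3,5-dimethoxyphenyl]-5-bromo-4H-pyran-4-one | O=c1c(Br)cocc1-c1cc(OC)c(OCc2ccccc2)c(OC)c1 | intermediate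
8 | trimethyl orthopropionate (1,1,1-trimethoxypropane) | CCC(OC)(OC)OC | starting material
9 | 1,1-dimethoxyprop-1-ene | CC=C(OC)OC | intermediate
10 | acetyl chloride | CC(=O)Cl | starting material
11 | 4,4-dimethoxy-3-methylbut-3-en-2-one | COC(OC)=C(C)C(C)=O | intermediate
12 | 1,1-dimethoxy-2-methyl-3-(trimethylsilyloxy)buta-1,3-diene | COC(OC)=C(C)C(=C)O[Si](C)(C)C | intermediate
13 | 3-[4-(benzyloxy)-3,5-dimethoxyphenyl]-5-bromo-4-(trimethylsilyloxy)pyrylium trifluoromethanesulfonate (not isolated) | COc1cc(-c2c[o+]cc(Br)c2O[Si](C)(C)C)cc(OC)c1OCc1ccccc1.[O-]S(=O)(=O)C(F)(F)F | intermediate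
14 | 1-{5-[4-(benzyloxy)-3,5-dimethoxyphenyl]-3-bromo-4-(trimethylsilyloxy)-2H-pyran-2-yl}-4,4-dimethoxy-3-methylbut-3-en-2-one (racemic, not isolated) | COC(OC)=C(C)C(=O)CC1OC=C(c2cc(OC)c(OCc3ccccc3)c(OC)c2)C(O[Si](C)(C)C)=C1Br | intermediate
15 | 3-[4-(benzyloxy)-3,5-dimethoxyphenyl]-4a-bromo-5-methoxy-6-methyl-8,8a-dihydro-4H-chromene-4,7(4aH)-dione (racemic, ring-fusion configuration not fixed, not isolated) | COC1=C(C)C(=O)CC2OC=C(c3cc(OC)c(OCc4ccccc4)c(OC)c3)C(=O)C12Br | intermediate
16 | 3-[4-(benzyloxy)-3,5-dimethoxyphenyl]-7-hydroxy-5-methoxy-6-methyl-4H-chromen-4-one | COc1cc(-c2coc3cc(O)c(C)c(OC)c3c2=O)cc(OC)c1OCc1ccccc1 | intermediate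
17 | 7-hydroxy-3-(4-hydroxy-3,5-dimethoxyphenyl)-5-methoxy-6-methyl-4H-chromen-4-one | COc1cc(-c2coc3cc(O)c(C)c(OC)c3c2=O)cc(OC)c1O | target

**Step count**
- Total step count: 9.
- Longest linear sequence: 5 steps (4 → 5 → 6 → 7 → 16 → 17). The diene branch 8 → 9 → 11 → 12 → 16 → 17 is equally long.

**Steps most likely to fail**

**1. Step 8 (Proposed new method).**
- What may go wrong:
  - The diene may add at C2 instead of C6.
  - The cascade may stall after the first C–C bond, because a brominated enol ether is a weak nucleophile towards a hindered, strongly stabilised cation.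
  - Adventitious acid may hydrolyse the ketene-acetal unit to the ester, so that closure would end in a 5-hydroxyl.
  - The ring-fusion carbon may give up bromine as a positive halogen instead of losing HBr.
- Fallback: build ring A from a phloroglucinol-type ketone and close ring C onto it, using known chemistry only. It sets out from boronate 6 and comes back to the route at target 17.
  - Purchased 1-(2,4,6-trihydroxy-3-methylphenyl)ethanone F1 is benzylated twice (BnBr, 2 equiv, K2CO3, acetone). This should spare the hydrogen-bonded and more hindered hydroxyl between acetyl and methyl, giving 1-[4,6-bis(benzyloxy)-2-hydroxy-3-methylphenyl]ethanone F2.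
  - Forcing methylation (MeI, K2CO3, DMF, 60 °C) gives 1-[4,6-bis(benzyloxy)-2-methoxy-3-methylphenyl]ethanone F3.
  - Chelation-directed cleavage of the benzyl ether ortho to the carbonyl (MgBr2·OEt2, toluene/Et2O, reflux) gives 1-[4-(benzyloxy)-6-hydroxy-2-methoxy-3-methylphenyl]ethanone F4.
  - DMF dimethyl acetal (95 °C) gives (E)-1-[4-(benzyloxy)-6-hydroxy-2-methoxy-3-methylphenyl]-3-(dimethylamino)prop-2-en-1-one F5.
  - Iodine in MeOH closes ring C to 7-(benzyloxy)-3-iodo-5-methoxy-6-methyl-4H-chromen-4-one F6.
  - Suzuki–Miyaura coupling with 6 gives 7-(benzyloxy)-3-[4-(benzyloxy)-3,5-dimethoxyphenyl]-5-methoxy-6-methyl-4H-chromen-4-one F7.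
  - Hydrogenolysis of both benzyl ethers under the conditions of step 9 gives 17.

**2. Step 4.**
- What may go wrong: the second C–Br bond may couple as well, and aqueous base may open the strongly electrophilic dibromopyranone ring.
- Fallback: replace statistical desymmetrisation by chemoselective coupling of a mixed dihalide. It sets out from 1 and comes back at 7.
  - One equivalent of bromine under the conditions of step 1 gives 2, now isolated.
  - Iodination of the free enol-ether carbon C5 (I2, CAN, MeCN, 60 °C) gives 3-bromo-5-iodo-4H-pyran-4-one F8.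
  - The C–I bond is coupled with one equivalent of 6 (Pd(PPh3)4, K3PO4, dioxane/H2O, rt to 40 °C), below the temperature at which the C–Br bond should react. This gives 7.

**3. Step 6.**
- What may go wrong: chloride or pyridine may demethylate the dimethoxycarbenium intermediate faster than it loses its proton. That would lead to the β-keto ester and not to the acyl ketene acetal.
- Fallback: make the two C–O bonds last, under basic conditions. It sets out from 10 and comes back at 11, and it makes step 5 unnecessary.
  - AlCl3-mediated acylation of purchased 1,1-dichloroprop-1-ene F9 with 10 (CH2Cl2, 0 °C) gives 4,4,4-trichloro-3-methylbutan-2-one F10.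
  - Et3N removes HCl to give 4,4-dichloro-3-methylbut-3-en-2-one F11.
  - Two vinylic addition–eliminations with NaOMe (2.1 equiv, MeOH, 0 °C → rt) give 11.

**Further compounds**
F1 | step 8 | 1-(2,4,6-trihydroxy-3-methylphenyl)ethanone (purchased) | CC(=O)c1c(O)cc(O)c(C)c1O
F2 | step 8 | 1-[4,6-bis(benzyloxy)-2-hydroxy-3-methylphenyl]ethanone | CC(=O)c1c(O)c(C)c(OCc2ccccc2)cc1OCc1ccccc1
F3 | step 8 | 1-[4,6-bis(benzyloxy)-2-methoxy-3-methylphenyl]ethanone | CC(=O)c1c(OC)c(C)c(OCc2ccccc2)cc1OCc1ccccc1
F4 | step 8 | 1-[4-(benzyloxy)-6-hydroxy-2-methoxy-3-methylphenyl]ethanone | CC(=O)c1c(OC)c(C)c(OCc2ccccc2)cc1O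
F5 | step 8 | (E)-1-[4-(benzyloxy)-6-hydroxy-2-methoxy-3-methylphenyl]-3-(dimethylamino)prop-2-en-1-one | CN(C)/C=C/C(=O)c1c(OC)c(C)c(OCc2ccccc2)cc1O
F6 | step 8 | 7-(benzyloxy)-3-iodo-5-methoxy-6-methyl-4H-chromen-4-one | COc1c(C)c(OCc2ccccc2)cc2occ(I)c(=O)c12
F7 | step 8 | 7-(benzyloxy)-3-[4-(benzyloxy)-3,5-dimethoxyphenyl]-5-methoxy-6-methyl-4H-chromen-4-one | COc1cc(-c2coc3cc(OCc4ccccc4)c(C)c(OC)c3c2=O)cc(OC)c1OCc1ccccc1
F8 | step 4 | 3-bromo-5-iodo-4H-pyran-4-one | O=c1c(Br)cocc1I
F9 | step 6 | 1,1-dichloroprop-1-ene (purchased) | CC=C(Cl)Cl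
F10 | step 6 | 4,4,4-trichloro-3-methylbutan-2-one (racemic) | CC(=O)C(C)C(Cl)(Cl)Cl
F11 | step 6 | 4,4-dichloro-3-methylbut-3-en-2-one | CC(=O)C(C)=C(Cl)Cl
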